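## Retrosynthetic overview
1. The last step removes two MOM ethers. The chelated 2'-OH is never protected.
2. Disconnecting the enone Cα=Cβ bond (Claisen–Schmidt) gives 4-MOMO-3,5-diprenylbenzaldehyde and 2-hydroxy-4-MOMO-acetophenone. The E geometry is set here.
3. Disconnecting both aryl–prenyl bonds (double Stille) gives the MOM ether of 3,5-dibromo-4-hydroxybenzaldehyde and prenyltributylstannane.
4. The ketone partner comes from 2,4-dihydroxyacetophenone by selective 4-O-MOM protection.
5. No ring is formed, because both benzene rings are bought intact.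

Assumption: abyssinone VI is achiral, so "single enantiomer" does not apply. The only stereochemical element to control is the E-alkene.

## Route

**Step 1**
Reactants: 1, 3,5-dibromo-4-hydroxybenzaldehyde; 2, chloromethyl methyl ether (MOMCl)
Product: 3, 3,5-dibromo-4-(methoxymethoxy)benzaldehyde (C9H8Br2O3)
Conditions: MOMCl (1.5 equiv), i-Pr2NEt (2 equiv), CH2Cl2, 0 °C → rt, 3 h
Reagents that add atoms: MOMCl, COCCl
Why: This is a Williamson-type O-alkylation of the acidic 2,6-dibromophenol with a very reactive α-chloroether, and it removes the acidic OH that would protodestannylate the allylstannane in step 2 and deactivate the aldehyde in step 4.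

**Step 2**
Reactants: 3, 3,5-dibromo-4-(methoxymethoxy)benzaldehyde; 4, tributyl(3-methylbut-2-en-1-yl)stannane
Product: 5, 4-(methoxymethoxy)-3,5-bis(3-methylbut-2-en-1-yl)benzaldehyde (C19H26O3)
Conditions: 4 (2.6 equiv), Pd(PPh3)4 (10 mol %), degassed DMF, 100 °C, 16 h; aq KF work-up
Reagents that add atoms: prenyltributylstannane, CCCC[Sn](CCCC)(CCCC)CC=C(C)C (two prenyl units are delivered)
Why: This is a double Stille coupling in which reductive elimination occurs at the less substituted allyl terminus to give the linear prenyl arene, and the stannane tolerates the free aldehyde, whereas prenyl-boron or prenyl-zinc reagents would add to it.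

**Step 3**
Reactants: 6, 2,4-dihydroxyacetophenone; 2, MOMCl
Product: 7, 1-[2-hydroxy-4-(methoxymethoxy)phenyl]ethan-1-one (C10H12O4)
Conditions: MOMCl (1.1 equiv), K2CO3 (2 equiv), acetone, 0 °C → rt, 4 h
Reagents that add atoms: MOMCl, COCCl
Why: This is a regioselective O-alkylation, because the 2-OH is hydrogen-bonded to the carbonyl and is a poor nucleophile, so only the 4-OH reacts with a weak base and about one equivalent of MOMCl.

**Step 4**
Reactants: 5, 4-(methoxymethoxy)-3,5-bis(3-methylbut-2-en-1-yl)benzaldehyde; 7, 1-[2-hydroxy-4-(methoxymethoxy)phenyl]ethan-1-one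
Product: 8, (E)-1-[2-hydroxy-4-(methoxymethoxy)phenyl]-3-[4-(methoxymethoxy)-3,5-bis(3-methylbut-2-en-1-yl)phenyl]prop-2-en-1-one (C29H36O6)
Conditions: KOH (50% aq, ~12 equiv), EtOH, N2, 0 °C → rt, 24–48 h; then cold 1 M HCl to pH 5–6
Reagents that add atoms: none
Why: This is a Claisen–Schmidt aldol condensation with a non-enolisable aldehyde, its E1cB dehydration gives the thermodynamically favoured E-enone only, and the MOM ethers and prenyl groups are inert to hydroxide.

**Step 5**
Reactants: 8, bis-MOM chalcone
Product: 9, abyssinone VI, (E)-1-(2,4-dihydroxyphenyl)-3-[4-hydroxy-3,5-bis(3-methylbut-2-en-1-yl)phenyl]prop-2-en-1-one (C25H28O4)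
Conditions: 3 M aq HCl, MeOH, 50 °C, ca. 45–60 min (TLC-monitored, quenched with NaHCO3 at full conversion)
Reagents that add atoms: none
Why: This is an acid-catalysed acetal solvolysis of aryl MOM ethers, which is much faster than protonation of the trisubstituted prenyl alkenes (chroman formation) or chalcone-to-flavanone cyclisation of a chelated 2'-hydroxychalcone lacking a 6'-OH, so the E-alkene and both prenyl groups survive a short exposure.

## Compound list
| No. | Name | SMILES | Role |
|---|---|---|---|
| 1 | 3,5-dibromo-4-hydroxybenzaldehyde | O=Cc1cc(Br)c(O)c(Br)c1 | starting material |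
| 2 | chloromethyl methyl ether (MOMCl) | COCCl | starting material |
| 3 | 3,5-dibromo-4-(methoxymethoxy)benzaldehyde | COCOc1c(Br)cc(C=O)cc1Br | intermediate |
| 4 | tributyl(3-methylbut-2-en-1-yl)stannane | CCCC[Sn](CCCC)(CCCC)CC=C(C)C | starting material |
| 5 | 4-(methoxymethoxy)-3,5-bis(3-methylbut-2-en-1-yl)benzaldehyde | COCOc1c(CC=C(C)C)cc(C=O)cc1CC=C(C)C | intermediate |
| 6 | 2,4-dihydroxyacetophenone | CC(=O)c1ccc(O)cc1O | starting material |
| 7 | 1-[2-hydroxy-4-(methoxymethoxy)phenyl]ethan-1-one | COCOc1ccc(C(C)=O)c(O)c1 | intermediate |
| 8 | (E)-1-[2-hydroxy-4-(methoxymethoxy)phenyl]-3-[4-(methoxymethoxy)-3,5-bis(3-methylbut-2-en-1-yl)phenyl]prop-2-en-1-one | COCOc1ccc(C(=O)/C=C/c2cc(CC=C(C)C)c(OCOC)c(CC=C(C)C)c2)c(O)c1 | intermediate |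
| 9 | abyssinone VI | CC(C)=CCc1cc(/C=C/C(=O)c2ccc(O)cc2O)cc(CC=C(C)C)c1O | target |

## Summary
Total step count: 5
Longest linear sequence: 4 (1 → 3 → 5 → 8 → 9)

Three steps most likely to fail, each with one fallback:

1. **Step 2, double Stille prenylation.**
   - Risks: incomplete second coupling next to the OMOM group, some branched (reverse-prenyl) product, and Pd-mediated allylation of the aldehyde.
   - Fallback: drop the cross-coupling. Make 4-hydroxy-3,5-diprenylbenzaldehyde directly by ortho,ortho'-C-alkylation of 4-hydroxybenzaldehyde phenoxide with prenyl bromide in aqueous KOH, where water favours C- over O-alkylation. Then protect it as the MOM ether to reach 5. The step count is the same, the yield is lower, and no metal is used.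

2. **Step 5, acidic MOM removal.**
   - Risks: cyclisation of an o-prenylphenol to a 2,2-dimethylchroman, and isomerisation to the flavanone.
   - Fallback: change the protecting-group strategy to SEM ethers, using SEMCl in steps 1 and 3. SEM ethers survive the Stille and KOH steps and are cleaved by fluoride (TBAF, THF/DMPU), so the prenylated chalcone never meets acid.

3. **Step 4, Claisen–Schmidt condensation.**
   - Risks: slow reaction, because 7 is present as its 2-phenoxide and the aldehyde is electron-rich, plus Cannizzaro reaction and flavanone by-products.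
   - Fallback: form the alkene by Wittig olefination instead. Convert 2,4-bis(methoxymethoxy)acetophenone to its α-bromide and then to the stabilised ylide ArC(O)CH=PPh3. Heat this ylide with aldehyde 5 in toluene, which is neutral and E-selective, and then carry out the same deprotection.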